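The constants are hidden, so the reckoning for this flask has to come from the amber and violet runs.

| flask | substrate | remark | time |
|---|---|---|---|
| amber | 0.10 M | run made earlier |  |
| violet | 0.40 M | run made earlier |  |
| flask | 0.20 M |  | 2.0 h |

| run | time / min | target / % | crystals / % |
|---|---|---|---|
| amber | 8.00 | 84 | 84 |
| amber | 25.0 | 83 | 82 |
| amber | 40.0 | 84 | 77 |
| amber | 60.0 | 79 | 77 |
| amber | 90.0 | 74 | 70 |
| violet | 8.00 | 88 | 88 |
| violet | 15.0 | 89 | 91 |
| violet | 25.0 | 89 | 86 |
| violet | 50.0 | 89 | 88 |
| violet | 90.0 | 87 | 89 |

(standard deviation of a reading: 1.5 percentage points)

- what is said of target includes crystals
- crystals is a solid; its amount is given per volume of the solution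
- on the list of suspects stand: substrate <-> target; substrate <-> isomer of the product; substrate <-> third isomer; crystals <-> target

- the target and crystals together standing at 2.0 h, as a percentage of the substrate charged
- concentration of target in solution at 2.0 h, in percent of saturation

Start the count from the main step: substrate goes to target, target falls out, and the whole charge stands as target and crystals. In the amber run target and crystals agree within the scatter, 84 % against 84 % at 8.00 min, so little target stays dissolved.

Add the two other isomers. The early plateaus stand at 84 % in the amber run and 89 % in the violet run. The flask's charge lies midway between them on a ratio scale, so my plateau is 86.5 %.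

Add the slow loss afterwards. Its measure is the emptying time: the time a steady, zero-order drain needs to take a whole charge. The amber readings give 13.7 h. The violet readings, whose loss is little above the scatter, give 54.2 h, which is longer by a factor of 3.96, against 4.00 in charge. These two readings carry the scatter, but I take the emptying time to scale with the charge, and that makes it 27.3 h for the flask. From 8.00 min to 2.0 h the drain takes 6.83 % of the charge, which leaves 79.7 %. The emptying time is longer than the time asked, so crystals should still stand and hold the solution near saturation.

The forecast gives 81 % (77.5 % to 84.5 %), 1.3 percentage points above my figure, and 99 % (92 % to 103 %). Its ground: “saturated target feeds slowly through substrate into the other isomers, independent of crystal mass”.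

The flask gives 80.2 % and 96.3 %, both inside the forecast's ranges.

    substrate ⇌ target (K = 0.740, k = 0.0160 /s)
    substrate ⇌ isomer of the product (K = 25.0, k = 3.00 × 10⁻⁴ /s)
    substrate ⇌ third isomer (K = 98.0, k = 5.70 × 10⁻⁴ /s)
    crystals ⇌ target, rate k4*(cs4 - [target]) while solid is left; crystals form when [target] > cs4 (solubility = 2.60 mM, k = 0.0260 /s)

The flask holds 80.2 % in part because target is poorly soluble and in part because the time is short: without the low solubility the same run gives 1.79 %, and ten times as long gives 14.5 %. The emptying time, carried to 20.0 h, reckons 13.7 % for this flask. For the neighbour flask charged with 0.080 M the same scaling reckons an emptying time of 10.9 h, so from the amber plateau, read at a larger charge than this neighbour's, it should reach 66.9 % at 2.0 h; the neighbour flask gives 63.5 %.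

Readings and results stem from a simulated flask for an exercise.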